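**Retrosynthetic overview**
- Feature: the plan rests on the C3–C4 bond of ring C. C3 is a tertiary carbon, benzylic to ring B through C1'. C4 is the ketone carbon held by ring A at C4a. The O1–C2 bridge already ties C3 to ring A at C8a, so this bond can be made last and within one molecule.
- The target comes from its 7,4'-diacetate by near-neutral deacetylation. Cutting C3–C4 of the diacetate gives a racemic benzylic chloride and an aroyl chloride joined through O1–C2, to be closed with nickel, a chiral bis(oxazoline) and Mn.
- The dichloride comes from a hydroxy acid, and that from an O1–C2 ether of a 5-prenylsalicylate with a ring B phenacyl halide. The chelated 2-OH is the less reactive phenol, so the 4-OH is blocked first.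
- Ring A piece: the C6–prenyl bond by Stille coupling of the 5-bromide. Ring B piece: the C1'–C3 bond by Friedel–Crafts chloroacetylation para to the acylated phenol.
- Rings A and B are bought. Ring C is the only ring formed, in the key step.

Key step: step 9

Assumption: which antipode of the bis(oxazoline) gives (S) at C3 in a ring-closing mode cannot be derived safely from the open-chain reaction. A pilot run decides, and both antipodes are equally available.

**Step 1**
Reactants: 1 methyl 5-bromo-2,4-dihydroxybenzoate
Product: 2 methyl 5-bromo-2-hydroxy-4-(pivaloyloxy)benzoate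
Conditions: PivCl (1.05 equiv), Et3N (1.2 equiv), CH2Cl2, 0 °C
Reagents that add atoms: pivaloyl chloride CC(C)(C)C(Cl)=O
Why: Chemoselective O-acylation, in which the 2-OH is held in a hydrogen bond to the ester carbonyl, so the freer and more acidic 4-OH (which would otherwise be alkylated first in step 5) is esterified, and the pivalate also makes the aryl bromide less electron-rich for step 2.

**Step 2**
Reactants: 2 methyl 5-bromo-2-hydroxy-4-(pivaloyloxy)benzoate; 3 tributyl(3-methylbut-2-enyl)stannane
Product: 4 methyl 2-hydroxy-5-(3-methylbut-2-enyl)-4-(pivaloyloxy)benzoate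
Conditions: Pd(PPh3)4 (5 mol %), DMF, 100 °C, argon
Reagents that add atoms: none
Why: Stille coupling of an aryl bromide with an allylic stannane, which with PPh3-ligated palladium should join the arene to the unsubstituted allyl terminus (linear prenyl group), while the neutral medium leaves ester, pivalate and chelated phenol alone.

**Step 3**
Reactants: 5 2,5-dimethoxyphenol
Product: 6 2,5-dimethoxyphenyl pivalate
Conditions: PivCl (1.1 equiv), Et3N (1.3 equiv), DMAP (5 mol %), CH2Cl2, 0 °C to rt
Reagents that add atoms: pivaloyl chloride CC(C)(C)C(Cl)=O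
Why: Ordinary phenol esterification, which blocks the phenol against self-alkylation in step 5 and keeps the oxygen an ortho/para director for step 4.

**Step 4**
Reactants: 6 2,5-dimethoxyphenyl pivalate; 7 chloroacetyl chloride
Product: 8 4-(chloroacetyl)-2,5-dimethoxyphenyl pivalate
Conditions: AlCl3 (2.5 equiv), CH2Cl2, 0 °C, 1 h; ice/dilute HCl
Reagents that add atoms: none
Why: Friedel–Crafts acylation at C4, the usual site of attack in 1,2,4-trioxygenated benzenes (para to the acyloxy group and ortho to the 5-methoxy group, whereas C3 is meta to the acyloxy group and C6 is flanked on both sides), run cold and short so that neither Fries rearrangement nor cleavage of the methoxy group next to the new ketone sets in.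

**Step 5**
Reactants: 4 methyl 2-hydroxy-5-(3-methylbut-2-enyl)-4-(pivaloyloxy)benzoate; 8 4-(chloroacetyl)-2,5-dimethoxyphenyl pivalate
Product: 10 methyl 2-{2-[2,5-dimethoxy-4-(pivaloyloxy)phenyl]-2-oxoethoxy}-5-(3-methylbut-2-enyl)-4-(pivaloyloxy)benzoate, via iodo ketone 9 (not isolated)
Conditions: 8, NaI (1.1 equiv), acetone, 20 °C, 1 h; then 4, K2CO3 (1.5 equiv), 40 °C
Reagents that add atoms: none
Why: Finkelstein exchange followed by Williamson ether synthesis at the only free phenol, where the very reactive phenacyl iodide lets the sluggish chelated phenoxide react at 40 °C with a weak base, which should hold back pivalate transfer and Dieckmann-type closure of the product onto its ester.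

**Step 6**
Reactants: 10 methyl 2-{2-[2,5-dimethoxy-4-(pivaloyloxy)phenyl]-2-oxoethoxy}-5-(3-methylbut-2-enyl)-4-(pivaloyloxy)benzoate
Product: 11 methyl 2-{2-[2,5-dimethoxy-4-(pivaloyloxy)phenyl]-2-hydroxyethoxy}-5-(3-methylbut-2-enyl)-4-(pivaloyloxy)benzoate (racemic)
Conditions: NaBH4 (1.0 equiv), THF/MeOH 4:1, −10 °C
Reagents that add atoms: none
Why: Borohydride reduction of an activated alpha-aryloxy aryl ketone, fast enough in the cold to spare the esters, with the carbinol centre left racemic on purpose because it is erased at the radical stage of step 9.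

**Step 7**
Reactants: 11 methyl 2-{2-[2,5-dimethoxy-4-(pivaloyloxy)phenyl]-2-hydroxyethoxy}-5-(3-methylbut-2-enyl)-4-(pivaloyloxy)benzoate (racemic)
Product: 13 4-acetoxy-2-[2-(4-acetoxy-2,5-dimethoxyphenyl)-2-hydroxyethoxy]-5-(3-methylbut-2-enyl)benzoic acid (racemic), via triol acid 12 (not isolated)
Conditions: NaOH (8 equiv), dioxane/H2O 1:1, 70 °C, argon; cool to 0 °C, Ac2O (6 equiv) in portions; cold 1 M HCl to pH 3
Reagents that add atoms: sodium hydroxide [Na+].[OH-] (carboxyl oxygen); acetic anhydride CC(=O)OC(C)=O
Why: Saponification of the methyl ester and both aryl pivalates, then Schotten–Baumann-type acetylation in cold aqueous alkali, where only the phenoxides are acylated, the secondary alcohol is not, any mixed anhydride of the carboxylate hydrolyses back, and the sensitive para-hydroxybenzylic alcohol is never isolated.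

**Step 8**
Reactants: 13 4-acetoxy-2-[2-(4-acetoxy-2,5-dimethoxyphenyl)-2-hydroxyethoxy]-5-(3-methylbut-2-enyl)benzoic acid (racemic)
Product: 14 4-acetoxy-2-[2-(4-acetoxy-2,5-dimethoxyphenyl)-2-chloroethoxy]-5-(3-methylbut-2-enyl)benzoyl chloride (racemic)
Conditions: 1-chloro-N,N,2-trimethylprop-1-en-1-amine (2.4 equiv), CH2Cl2, 0 °C to 20 °C; volatiles off under high vacuum, crude product used at once
Reagents that add atoms: 1-chloro-N,N,2-trimethylprop-1-en-1-amine CC(C)=C(Cl)N(C)C
Why: Neutral chlorination with an alpha-chloroenamine, which turns acids into acid chlorides and alcohols into chlorides through acyloxy- and alkoxy-iminium chlorides with an amide as the only by-product, so no HCl is set free to add to the prenyl alkene (the weakness of thionyl chloride here), and the excess reagent engages both OH groups together so that a hydroxy acid chloride has little time to lactonise.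

**Step 9**
Reactants: 14 4-acetoxy-2-[2-(4-acetoxy-2,5-dimethoxyphenyl)-2-chloroethoxy]-5-(3-methylbut-2-enyl)benzoyl chloride (racemic)
Product: 15 (3S)-7-acetoxy-3-(4-acetoxy-2,5-dimethoxyphenyl)-6-(3-methylbut-2-enyl)chroman-4-one
Conditions: NiCl2(dme) (20 mol %), Ph-BOX [2,2'-(propane-2,2-diyl)bis(4-phenyl-4,5-dihydrooxazole)] (24 mol %, the enantiomer that delivers (S) at C3), Mn powder (3 equiv), 2,6-dimethylbenzoic acid (0.75 equiv), 3 Å MS, THF/DMA 7:3, 20 °C, 14 added by syringe pump over 8 h (final 0.01 M)
Reagents that add atoms: none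
Why: Proposed new method: ligated zerovalent nickel should insert into the aroyl C–Cl bond of 14 far faster than it touches the secondary C–Cl bond, a monovalent nickel species (a second centre, or the acyl complex itself after one-electron reduction by Mn) then abstracts the benzylic chlorine, and the planar C3 radical, identical from either enantiomer of 14, is trapped by the acyl–nickel centre at the other end of the O1–C2 bridge to give a trivalent acyl(benzyl)nickel species that forms C3–C4 by reductive elimination while Mn ends up as MnCl2. The closest known reaction type is the two-component nickel/bis(oxazoline)/Mn enantioconvergent reductive coupling of acid chlorides with racemic secondary benzylic chlorides to acyclic alpha-aryl ketones; new here are the ring-closing mode, the ortho-alkoxy aroyl chloride and the beta-aryloxy group on the benzylic partner. Ring C, the six-membered pyranone, closes by radical capture at the tethered metal (seven-membered nickelacycle of Ni, C4, C4a, C8a, O1, C2 and C3) followed by ring-contracting reductive elimination, not by radical addition to an arene or a carbonyl group. C3 is set by the catalyst alone, since the ligand decides which face of the prochiral radical is bound and eliminated, and the base-free, weakly acidic medium should keep the new alpha-aryl ketone from enolising. The step needs ring closure to outrun coupling between molecules, which the bridge, the slow addition and the high nickel loading secure, and it needs C–C bond formation to outrun ionisation of the chloride and loss of the beta-aryloxy group, for which the 4'-acetate para to C3 withdraws electron density from the benzylic position.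

**Step 10**
Reactants: 15 (3S)-7-acetoxy-3-(4-acetoxy-2,5-dimethoxyphenyl)-6-(3-methylbut-2-enyl)chroman-4-one
Product: 16 (3S)-7-hydroxy-3-(4-hydroxy-2,5-dimethoxyphenyl)-6-(3-methylbut-2-enyl)chroman-4-one
Conditions: NH4OAc (10 equiv), MeOH/H2O 4:1, 20 °C, stopped as soon as 15 and the monoacetates are consumed
Reagents that add atoms: none
Why: Ammonium acetate-mediated solvolysis of aryl acetates at near-neutral pH, mild enough that the acidic C3–H should not exchange and free of acid that could cyclise the ortho-prenylphenol.

**Compound list**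
1 | methyl 5-bromo-2,4-dihydroxybenzoate | COC(=O)c1cc(Br)c(O)cc1O | starting material
2 | methyl 5-bromo-2-hydroxy-4-(pivaloyloxy)benzoate | COC(=O)c1cc(Br)c(OC(=O)C(C)(C)C)cc1O | intermediate
3 | tributyl(3-methylbut-2-enyl)stannane | CC(C)=CC[Sn](CCCC)(CCCC)CCCC | starting material
4 | methyl 2-hydroxy-5-(3-methylbut-2-enyl)-4-(pivaloyloxy)benzoate | COC(=O)c1cc(CC=C(C)C)c(OC(=O)C(C)(C)C)cc1O | intermediate
5 | 2,5-dimethoxyphenol | COc1ccc(OC)c(O)c1 | starting material
6 | 2,5-dimethoxyphenyl pivalate | COc1ccc(OC)c(OC(=O)C(C)(C)C)c1 | intermediate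
7 | chloroacetyl chloride | ClCC(Cl)=O | starting material
8 | 4-(chloroacetyl)-2,5-dimethoxyphenyl pivalate | COc1cc(C(=O)CCl)c(OC)cc1OC(=O)C(C)(C)C | intermediate
9 | 4-(iodoacetyl)-2,5-dimethoxyphenyl pivalate | COc1cc(C(=O)CI)c(OC)cc1OC(=O)C(C)(C)C | intermediate (not isolated)
10 | methyl 2-{2-[2,5-dimethoxy-4-(pivaloyloxy)phenyl]-2-oxoethoxy}-5-(3-methylbut-2-enyl)-4-(pivaloyloxy)benzoate | COC(=O)c1cc(CC=C(C)C)c(OC(=O)C(C)(C)C)cc1OCC(=O)c1cc(OC)c(OC(=O)C(C)(C)C)cc1OC | intermediate
11 | methyl 2-{2-[2,5-dimethoxy-4-(pivaloyloxy)phenyl]-2-hydroxyethoxy}-5-(3-methylbut-2-enyl)-4-(pivaloyloxy)benzoate, racemic | COC(=O)c1cc(CC=C(C)C)c(OC(=O)C(C)(C)C)cc1OCC(O)c1cc(OC)c(OC(=O)C(C)(C)C)cc1OC | intermediate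
12 | 4-hydroxy-2-[2-hydroxy-2-(4-hydroxy-2,5-dimethoxyphenyl)ethoxy]-5-(3-methylbut-2-enyl)benzoic acid, racemic, present in the flask as its trisodium salt | OC(=O)c1cc(CC=C(C)C)c(O)cc1OCC(O)c1cc(OC)c(O)cc1OC | intermediate (not isolated)
13 | 4-acetoxy-2-[2-(4-acetoxy-2,5-dimethoxyphenyl)-2-hydroxyethoxy]-5-(3-methylbut-2-enyl)benzoic acid, racemic | CC(=O)Oc1cc(OCC(O)c2cc(OC)c(OC(C)=O)cc2OC)c(C(O)=O)cc1CC=C(C)C | intermediate
14 | 4-acetoxy-2-[2-(4-acetoxy-2,5-dimethoxyphenyl)-2-chloroethoxy]-5-(3-methylbut-2-enyl)benzoyl chloride, racemic | CC(=O)Oc1cc(OC)c(C(Cl)COc2cc(OC(C)=O)c(CC=C(C)C)cc2C(Cl)=O)cc1OC | intermediate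
15 | (3S)-7-acetoxy-3-(4-acetoxy-2,5-dimethoxyphenyl)-6-(3-methylbut-2-enyl)chroman-4-one | COc1cc([C@H]2COc3cc(OC(C)=O)c(CC=C(C)C)cc3C2=O)c(OC)cc1OC(C)=O | intermediate
16 | (3S)-7-hydroxy-3-(4-hydroxy-2,5-dimethoxyphenyl)-6-(3-methylbut-2-enyl)chroman-4-one | COc1cc([C@H]2COc3cc(O)c(CC=C(C)C)cc3C2=O)c(OC)cc1O | target

**Totals**
Total step count: 10.
Longest linear sequence: 8 steps (1, 2, 5, 6, 7, 8, 9, 10). The ring B branch (3, 4, then 5–10) is equally long.

**Steps most likely to fail**

1. **Step 9 (key step).**
   - What may go wrong: the bridge may fragment by loss of the beta-aryloxy group from the benzylic radical or the benzyl–nickel species. The aroyl–nickel species may decarbonylate. Coupling between molecules may give oligomers or benzylic dimers. Face selection may be weak in a nickelacycle for which the ligand was never tuned.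
   - Fallback (known chemistry): it sets out from 14 and comes back at 15.
   - LiAlH(OtBu)3 (1.0 equiv) in THF at −78 °C reduces only the acid chloride, to racemic chloro aldehyde F1.
   - An N-heterocyclic carbene (bicyclic N-mesityl triazolium salt, 20 mol %, i-Pr2NEt, THF) turns the formyl carbon into an acyl anion equivalent, which displaces the tethered benzylic chloride. This is the known carbene-catalysed closure of O-(2-haloethyl)salicylaldehydes to chroman-4-ones, and it should give racemic diacetate F2.
   - Asymmetric transfer hydrogenation with dynamic kinetic resolution follows, with RuCl[(S,S)-TsDPEN](p-cymene), HCO2H/Et3N 5:2, EtOAc, 40 °C. It is known for isoflavanones, whose C3 epimerises under these conditions, and should give the cis alcohol (3S,4S)-isoflavan-4-ol diacetate F3.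
   - The triacetoxy periodinane DMP in CH2Cl2 at 0 °C restores the C4 ketone without touching C3 and gives 15.

2. **Step 8.**
   - What may go wrong: a transient hydroxy acid chloride may lactonise to the seven-membered benzodioxepinone. The electron-rich benzylic chloride may ionise or eliminate while the crude product is concentrated.
   - Fallback: it sets out from 13 and comes back at 14. It separates the two chlorinations by masking the acid.
   - Allyl bromide and KHCO3 in DMF at 20 °C give hydroxy allyl ester F4.
   - With no free acid present, the chloroenamine (1.2 equiv, CH2Cl2, 0 °C) gives chloro allyl ester F5.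
   - Pd(PPh3)4 (3 mol %) and PhSiH3 (2 equiv) in CH2Cl2 remove the allyl group under neutral conditions, much faster than zerovalent palladium attacks a secondary benzylic chloride, and give chloro acid F6.
   - One equivalent of the chloroenamine then gives 14, with no hydroxyl group left to lactonise.

3. **Step 10.**
   - What may go wrong: enolisation at C3 in the protic buffered medium may erode the enantiomeric purity. Slow cleavage of the hindered 4'-acetate would lengthen the exposure and make this worse.
   - Fallback: it sets out from 15 and comes back at 16. Chemical solvolysis is replaced by biocatalytic acyl transfer in a dry ether solvent.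
   - Conditions are immobilised Candida antarctica lipase B, n-BuOH (10 equiv), MTBE, 35 °C. This is the known lipase-catalysed alcoholysis of flavonoid aryl acetates, in which no dissolved base or buffer meets the ketone.
   - No new compound is made (F0).

**Further compounds**
F1 | step 9 | 4-acetoxy-2-[2-(4-acetoxy-2,5-dimethoxyphenyl)-2-chloroethoxy]-5-(3-methylbut-2-enyl)benzaldehyde, racemic | CC(=O)Oc1cc(OC)c(C(Cl)COc2cc(OC(C)=O)c(CC=C(C)C)cc2C=O)cc1OC
F2 | step 9 | racemic 7-acetoxy-3-(4-acetoxy-2,5-dimethoxyphenyl)-6-(3-methylbut-2-enyl)chroman-4-one | COc1cc(C2COc3cc(OC(C)=O)c(CC=C(C)C)cc3C2=O)c(OC)cc1OC(C)=O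
F3 | step 9 | (3S,4S)-7-acetoxy-3-(4-acetoxy-2,5-dimethoxyphenyl)-6-(3-methylbut-2-enyl)chroman-4-ol (3,4-cis) | COc1cc([C@H]2COc3cc(OC(C)=O)c(CC=C(C)C)cc3[C@H]2O)c(OC)cc1OC(C)=O
F4 | step 8 | allyl 4-acetoxy-2-[2-(4-acetoxy-2,5-dimethoxyphenyl)-2-hydroxyethoxy]-5-(3-methylbut-2-enyl)benzoate, racemic | CC(=O)Oc1cc(OCC(O)c2cc(OC)c(OC(C)=O)cc2OC)c(C(=O)OCC=C)cc1CC=C(C)C
F5 | step 8 | allyl 4-acetoxy-2-[2-(4-acetoxy-2,5-dimethoxyphenyl)-2-chloroethoxy]-5-(3-methylbut-2-enyl)benzoate, racemic | CC(=O)Oc1cc(OCC(Cl)c2cc(OC)c(OC(C)=O)cc2OC)c(C(=O)OCC=C)cc1CC=C(C)C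
F6 | step 8 | 4-acetoxy-2-[2-(4-acetoxy-2,5-dimethoxyphenyl)-2-chloroethoxy]-5-(3-methylbut-2-enyl)benzoic acid, racemic | CC(=O)Oc1cc(OCC(Cl)c2cc(OC)c(OC(C)=O)cc2OC)c(C(O)=O)cc1CC=C(C)C
F0 | step 10 | none | none
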